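**Retrosynthetic overview**

1. Numbering used throughout (drimane skeleton): ring A = C1–C5 + C10 (C3 carbinol, C4 gem-dimethyl), ring B = C5–C10, C11 = CH2O, C12 = exocyclic CH2.
2. Endgame disconnections: the C11–O aryl ether (Mitsunobu with umbelliferone), C8=C12 (methylenation of a C8 ketone), and C6=C7 (β-elimination of a C6 sulfonyl group from that ketone).
3. Key disconnection: the two ring-B bonds C6–C7 and C5–C10, made together by an intramolecular Diels–Alder reaction of an acyclic triene. Rings A and B close in the same operation; the coumarin is bought.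
4. Enabling feature: ring B is a cyclohexene retron one oxidation level away. Its diene C12=C8–C7=C6 corresponds to the enone C6=C7–C8=O, which is the adduct of a 2-alkoxydiene (C7=C8–C9=C10) and a vinyl sulfone (C5=C6). C10 and C5 are joined by the four carbons C1–C4 of ring A, which act as tether and carry the controlling C3 carbinol.
5. Triene assembly: C3 by asymmetric tert-prenylation of pent-4-ynal; the tetrasubstituted C9=C10 alkene by carbocupration/iodination of an alkynoate; C5=C6 by olefination; C7/C8 by Stille coupling.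

Key step: step 8

Assumption: the B-prenyl borane made from (−)-Ipc2BOMe is taken to add to 1 with the same facial sense as the parent B-allyl reagent, giving the (R)-carbinol; if the sense were opposite, the antipodal borane would be used.

**Route**

Step 1
Reactants: 1 pent-4-ynal
Product: 2 (R)-3,3-dimethyloct-1-en-7-yn-4-ol
Conditions: (−)-Ipc2BOMe, prenylmagnesium chloride, Et2O/THF, −78 °C to rt; then 1, −78 °C; NaOH, H2O2, 0 °C to rt
Reagents that add atoms: prenylmagnesium chloride (3-methylbut-2-en-1-ylmagnesium chloride), CC(C)=CC[Mg]Cl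
Why: Brown asymmetric allylboration in its tert-prenylation form, in which the B-prenyl borane adds through a closed chair transition state with allylic transposition, building the quaternary C4 with its vinyl group (C5=C6) and setting C3 as R by reagent control.

Step 2
Reactants: 2 (R)-3,3-dimethyloct-1-en-7-yn-4-ol
Product: 4 methyl (R)-6-[(methoxycarbonyl)oxy]-7,7-dimethylnon-8-en-2-ynoate, via dilithio derivative 3 (not isolated)
Conditions: n-BuLi (2.1 equiv), THF, −78 °C; ClCO2Me (2.5 equiv), −78 to 0 °C
Reagents that add atoms: methyl chloroformate, COC(=O)Cl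
Why: Double deprotonation followed by acylation with a chloroformate gives the alkynoate (ester carbon = C11) and at the same time masks the C3 hydroxyl as a methyl carbonate, with no stereocentre touched.

Step 3
Reactants: 4 methyl (R)-6-[(methoxycarbonyl)oxy]-7,7-dimethylnon-8-en-2-ynoate
Product: 6 methyl (2E,6R)-2-iodo-6-[(methoxycarbonyl)oxy]-3,7,7-trimethylnona-2,8-dienoate, via vinylcuprate 5 (not isolated)
Conditions: Me2CuLi (from MeLi and CuI, 1.3 equiv), THF, −78 °C; I2, THF, −78 °C
Reagents that add atoms: lithium dimethylcuprate, [Li+].C[Cu-]C; iodine, II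
Why: syn-Carbocupration of the alkynoate (cuprate conjugate addition) followed by iodinolysis of the α-cuprio ester with retention should fix the tetrasubstituted C9=C10 geometry, with the new methyl cis to iodine and the chain cis to the ester.

Step 4
Reactants: 6 methyl (2E,6R)-2-iodo-6-[(methoxycarbonyl)oxy]-3,7,7-trimethylnona-2,8-dienoate
Product: 7 (2E,6R)-2-iodo-3,7,7-trimethylnona-2,8-diene-1,6-diol
Conditions: i-Bu2AlH (7 equiv), CH2Cl2, −78 to 0 °C; aq. potassium sodium tartrate
Reagents that add atoms: none
Why: Hydride reduction of the conjugated ester to the allylic alcohol (C11–OH) with concurrent reductive removal of the carbonate, the vinyl iodide and the alkene geometry being inert to the aluminium hydride at this temperature.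

Step 5
Reactants: 7 (2E,6R)-2-iodo-3,7,7-trimethylnona-2,8-diene-1,6-diol
Product: 9 (3R,6E)-3,8-dihydroxy-7-iodo-2,2,6-trimethyloct-6-enal, via tetrol 8 (not isolated)
Conditions: OsO4 (2 mol %), NaIO4 (3 equiv), 2,6-lutidine, dioxane/H2O, rt
Reagents that add atoms: osmium tetroxide, O=[Os](=O)(=O)=O; sodium periodate, [Na+].[O-]I(=O)(=O)=O
Why: Lemieux–Johnson oxidative cleavage (dihydroxylation, then periodate glycol cleavage) should be chemoselective for the monosubstituted vinyl group over the hindered, iodine-deactivated tetrasubstituted alkene, and the aldehyde formed has no α-hydrogen.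

Step 6
Reactants: 9 (3R,6E)-3,8-dihydroxy-7-iodo-2,2,6-trimethyloct-6-enal
Product: 10 (2E,6R,8E)-2-iodo-3,7,7-trimethyl-9-(phenylsulfonyl)nona-2,8-diene-1,6-diol
Conditions: (EtO)2P(O)CH2SO2Ph, LiCl, DBU, MeCN, 0 °C to rt
Reagents that add atoms: diethyl [(phenylsulfonyl)methyl]phosphonate, CCOP(=O)(OCC)CS(=O)(=O)c1ccccc1
Why: Horner–Wadsworth–Emmons olefination under Masamune–Roush conditions tolerates the free hydroxyls and should give the (E)-vinyl sulfone (C5=C6), which cannot isomerise to an allyl sulfone because C4 is quaternary.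

Step 7
Reactants: 10 (2E,6R,8E)-2-iodo-3,7,7-trimethyl-9-(phenylsulfonyl)nona-2,8-diene-1,6-diol
Product: 11 (3E,7R,9E)-2-ethoxy-3-(hydroxymethyl)-4,8,8-trimethyl-10-(phenylsulfonyl)deca-1,3,9-trien-7-ol
Conditions: tributyl(1-ethoxyvinyl)stannane, Pd(PPh3)4 (5 mol %), CuI (10 mol %), DMF, 50 °C; filtration over Et3N-deactivated silica, used at once
Reagents that add atoms: tributyl(1-ethoxyvinyl)stannane, CCCC[Sn](CCCC)(CCCC)C(=C)OCC
Why: Stille cross-coupling (zerovalent palladium with CuI co-catalysis) of the vinyl iodide with retention of alkene geometry installs C7 and C8 as a 2-ethoxy-1,3-diene, the masked C8 ketone.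

Step 8
Reactants: 11 (3E,7R,9E)-2-ethoxy-3-(hydroxymethyl)-4,8,8-trimethyl-10-(phenylsulfonyl)deca-1,3,9-trien-7-ol
Product: 12 [(4R,4aS,6R,8aR)-2-ethoxy-6-hydroxy-5,5,8a-trimethyl-4-(phenylsulfonyl)-3,4,4a,5,6,7,8,8a-octahydronaphthalen-1-yl]methanol
Conditions: toluene (0.005 M), BHT, base-washed sealed tube, 150 °C
Reagents that add atoms: none
Why: A thermal, concerted intramolecular Diels–Alder reaction (normal electron demand) joins the 2-ethoxy-1,3-diene C7=C8–C9=C10 to the (E)-vinyl sulfone C5=C6; the closest known reaction type is the cycloaddition of (E)-1-sulfonyl-1,7,9-decatrienes to trans-fused octalins, here combined with a 2-alkoxydiene as a masked ketone. Ring B closes as the cyclohexene of the [4+2] event (C6–C7 and C5–C10 formed suprafacially on both partners) and ring A closes in the fused mode through the four-carbon tether C1–C4, whose length excludes the bridged, electronically preferred orientation, so regiochemistry is fixed by geometry and not by polarisation. C5 and C10 should arise trans from a chair-like tether with C4 exo and the sulfonyl group endo, in which every tether substituent except the unavoidable C4/C10 methyl pair is equatorial, whereas the cis-fused alternative must push the quaternary C4 under the diene against C9 and its CH2OH group. The absolute sense is relayed from C3, whose hydroxyl sits equatorial in that chair and so ends on the face of the C10 methyl, and the (E)-geometry of the dienophile places the sulfonyl group at C6 cis to H-5, a centre that is erased in step 9. The methyl group on C10 comes from the Z position of the diene terminus fixed in step 3, so the quaternary centre is created directly. The step needs trans over cis fusion and one diene face, secured by the E-sulfone, the gem-dimethyl group beside the dienophile and the equatorial C3 carbinol; the electron-poor sulfone together with the electron-rich alkoxydiene is what should let the congested C5–C10 bond form at about 150 °C.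

Step 9
Reactants: 12 [(4R,4aS,6R,8aR)-2-ethoxy-6-hydroxy-5,5,8a-trimethyl-4-(phenylsulfonyl)-3,4,4a,5,6,7,8,8a-octahydronaphthalen-1-yl]methanol
Product: 14 (1R,4aS,6R,8aR)-6-hydroxy-1-(hydroxymethyl)-5,5,8a-trimethyl-4a,5,6,7,8,8a-hexahydronaphthalen-2(1H)-one, via β-sulfonyl ketone 13 (not isolated)
Conditions: 1 M HCl, THF, rt; then DBU (1.2 equiv), CH2Cl2, 0 °C
Reagents that add atoms: water, O
Why: Acid hydrolysis of the enol ether protonates C9 on the face opposite the C10 methyl (which is also the thermodynamically preferred, equatorial CH2OH epimer), and the resulting β-sulfonyl ketone loses benzenesulfinate by E1cB elimination to give the C6=C7–C8=O enone.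

Step 10
Reactants: 14 (1R,4aS,6R,8aR)-6-hydroxy-1-(hydroxymethyl)-5,5,8a-trimethyl-4a,5,6,7,8,8a-hexahydronaphthalen-2(1H)-one
Product: 15 [(1R,4aS,6R,8aR)-6-hydroxy-5,5,8a-trimethyl-2-methylidene-1,2,4a,5,6,7,8,8a-octahydronaphthalen-1-yl]methanol
Conditions: Zn, CH2Br2, TiCl4 (pre-formed reagent, excess), THF/CH2Cl2, 0 °C to rt
Reagents that add atoms: dibromomethane, BrCBr
Why: Takai–Lombardo methylenation, a non-basic carbonyl olefination, converts the enone carbonyl into the exocyclic C8=C12 methylene without epimerising C9 or provoking retro-aldol loss of the β-hydroxymethyl group.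

Step 11
Reactants: 15 [(1R,4aS,6R,8aR)-6-hydroxy-5,5,8a-trimethyl-2-methylidene-1,2,4a,5,6,7,8,8a-octahydronaphthalen-1-yl]methanol; 16 umbelliferone (7-hydroxy-2H-chromen-2-one)
Product: 17 7-{[(1R,4aS,6R,8aR)-6-hydroxy-5,5,8a-trimethyl-2-methylidene-1,2,4a,5,6,7,8,8a-octahydronaphthalen-1-yl]methoxy}-2H-chromen-2-one
Conditions: PPh3, DIAD, THF, 0 to 40 °C
Reagents that add atoms: none
Why: Mitsunobu etherification of the primary C11 alcohol with the acidic phenol forms the aryl ether, while the hindered secondary C3 alcohol beside the gem-dimethyl group should not react and no stereocentre is touched.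

**Compound list**

1 | pent-4-ynal | C#CCCC=O | starting material
2 | (R)-3,3-dimethyloct-1-en-7-yn-4-ol | C=CC(C)(C)[C@H](O)CCC#C | intermediate
3 | dilithio derivative of 2 (lithium alkoxide and lithium acetylide) | [Li]C#CCC[C@@H](O[Li])C(C)(C)C=C | intermediate
4 | methyl (R)-6-[(methoxycarbonyl)oxy]-7,7-dimethylnon-8-en-2-ynoate | COC(=O)C#CCC[C@@H](OC(=O)OC)C(C)(C)C=C | intermediate
5 | lithium methyl(vinyl)cuprate from syn-addition to 4 (copper cis to the new methyl, chain cis to the ester) | C[Cu-]/C(C(=O)OC)=C(/CC[C@@H](OC(=O)OC)C(C)(C)C=C)C.[Li+] | intermediate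
6 | methyl (2E,6R)-2-iodo-6-[(methoxycarbonyl)oxy]-3,7,7-trimethylnona-2,8-dienoate | I/C(C(=O)OC)=C(/CC[C@@H](OC(=O)OC)C(C)(C)C=C)C | intermediate
7 | (2E,6R)-2-iodo-3,7,7-trimethylnona-2,8-diene-1,6-diol | I/C(CO)=C(/CC[C@@H](O)C(C)(C)C=C)C | intermediate
8 | (2E,6R)-2-iodo-3,7,7-trimethylnon-2-ene-1,6,8,9-tetrol (both C8 epimers) | I/C(CO)=C(/CC[C@@H](O)C(C)(C)C(O)CO)C | intermediate
9 | (3R,6E)-3,8-dihydroxy-7-iodo-2,2,6-trimethyloct-6-enal | I/C(CO)=C(/CC[C@@H](O)C(C)(C)C=O)C | intermediate
10 | (2E,6R,8E)-2-iodo-3,7,7-trimethyl-9-(phenylsulfonyl)nona-2,8-diene-1,6-diol | I/C(CO)=C(/CC[C@@H](O)C(C)(C)/C=C/S(=O)(=O)c1ccccc1)C | intermediate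
11 | (3E,7R,9E)-2-ethoxy-3-(hydroxymethyl)-4,8,8-trimethyl-10-(phenylsulfonyl)deca-1,3,9-trien-7-ol | C=C(OCC)/C(CO)=C(/CC[C@@H](O)C(C)(C)/C=C/S(=O)(=O)c1ccccc1)C | intermediate
12 | [(4R,4aS,6R,8aR)-2-ethoxy-6-hydroxy-5,5,8a-trimethyl-4-(phenylsulfonyl)-3,4,4a,5,6,7,8,8a-octahydronaphthalen-1-yl]methanol (trans-fused; 6-OH cis to 8a-CH3; sulfonyl cis to 4a-H) | CCOC1=C(CO)[C@]2(C)CC[C@@H](O)C(C)(C)[C@H]2[C@H](S(=O)(=O)c2ccccc2)C1 | intermediate
13 | (1R,4R,4aS,6R,8aS)-6-hydroxy-1-(hydroxymethyl)-5,5,8a-trimethyl-4-(phenylsulfonyl)octahydronaphthalen-2(1H)-one | O=C1C[C@@H](S(=O)(=O)c2ccccc2)[C@@H]2C(C)(C)[C@H](O)CC[C@@]2(C)[C@@H]1CO | intermediate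
14 | (1R,4aS,6R,8aR)-6-hydroxy-1-(hydroxymethyl)-5,5,8a-trimethyl-4a,5,6,7,8,8a-hexahydronaphthalen-2(1H)-one | O=C1C=C[C@@H]2C(C)(C)[C@H](O)CC[C@@]2(C)[C@@H]1CO | intermediate
15 | [(1R,4aS,6R,8aR)-6-hydroxy-5,5,8a-trimethyl-2-methylidene-1,2,4a,5,6,7,8,8a-octahydronaphthalen-1-yl]methanol | C=C1C=C[C@@H]2C(C)(C)[C@H](O)CC[C@@]2(C)[C@@H]1CO | intermediate
16 | umbelliferone (7-hydroxy-2H-chromen-2-one) | Oc1ccc2ccc(=O)oc2c1 | starting material
17 | 7-{[(1R,4aS,6R,8aR)-6-hydroxy-5,5,8a-trimethyl-2-methylidene-1,2,4a,5,6,7,8,8a-octahydronaphthalen-1-yl]methoxy}-2H-chromen-2-one | C=C1C=C[C@@H]2C(C)(C)[C@H](O)CC[C@@]2(C)[C@@H]1COc1ccc2ccc(=O)oc2c1 | target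

**Step count and risks**

Total steps: 11. Longest linear sequence: 11 steps (1 to 17); 16 enters in the last step.

Steps most likely to fail:

1. Step 8 (cycloaddition). The diene terminus C10 carries a methyl group in the Z position and both bond-forming carbons of C5–C10 are congested, so the cycloaddition may be slow enough for thermal decay or adventitious hydrolysis of the 2-ethoxydiene to compete. Facial discrimination by the single equatorial C3 hydroxyl and the preference for trans over cis fusion may also be incomplete. The fallback replaces the pericyclic step by a stepwise polar annulation (Michael addition, then aldol condensation); it sets out from 7 and comes back at 14. Stille coupling of 7 with tributyl(1-ethoxyvinyl)stannane (Pd(PPh3)4, CuI, DMF) would give (3E,7R)-2-ethoxy-3-(hydroxymethyl)-4,8,8-trimethyldeca-1,3,9-trien-7-ol F1, which is hydrolysed on acidic work-up (aq. HCl, THF) to (3E,7R)-7-hydroxy-3-(hydroxymethyl)-4,8,8-trimethyldeca-3,9-dien-2-one F2. Aldehyde-selective Wacker oxidation of the hindered terminal vinyl group (PdCl2(PhCN)2, CuCl2, AgNO2, t-BuOH/MeNO2, O2) would give (4R,7E)-4-hydroxy-8-(hydroxymethyl)-3,3,7-trimethyl-9-oxodec-7-enal F3. Pyrrolidine and AcOH (toluene, 60 °C) would then bring about intramolecular Michael addition of the aldehyde enamine carbon C5 to the enone carbon C10, closing ring A as (3R)-3-hydroxy-6-(1-hydroxy-3-oxobutan-2-yl)-2,2,6-trimethylcyclohexane-1-carbaldehyde F4. Aldol closure of the methyl ketone (C7) onto the aldehyde (C6) would give 4,6-dihydroxy-1-(hydroxymethyl)-5,5,8a-trimethyloctahydronaphthalen-2(1H)-one F5, which dehydrates to 14. In this sequence C5 and C9 stay epimerisable (γ and α to the enone carbonyl) and should settle in the trans-fused, equatorial arrangement, and C10 is set against C3 in a chair with the hydroxyl equatorial under conditions where the Michael addition can revert.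

2. Step 3 (carbocupration and iodination). The α-cuprio ester can leak into its allenolate form before or during iodinolysis, which would erode the C9=C10 geometry, and incomplete iodination would leave the protonated enoate. The fallback builds the same iodoalkene by hydroxyl-directed carbometalation of a propargylic alcohol; it sets out from 2 and comes back at 7. Double deprotonation of 2 (n-BuLi, 2.2 equiv) and addition to paraformaldehyde would give (R)-7,7-dimethylnon-8-en-2-yne-1,6-diol F6. Iron-catalysed syn-carbomagnesiation (MeMgBr in excess, Fe(acac)3 cat., THF) should then deliver methyl to the alkyne carbon distal to the propargylic oxygen and magnesium to the proximal one, and quenching the vinylmagnesium species with I2 gives 7 directly.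

3. Step 11 (etherification). Substitution at the β-branched C11 carbinol next to the quaternary C10 may be slow, so that elimination of the activated alcohol or recovery of 15 takes over. The fallback reverses the polarity of the bond formation; it sets out from 15 and comes back at 17. Palladium-catalysed C–O cross-coupling of the primary alcohol of 15 with 7-bromocoumarin (Pd2(dba)3, t-BuBrettPhos, Cs2CO3, toluene, 80 °C) uses the alcohol as the nucleophile toward an aryl electrophile, so no substitution at C11 is required, and the hindered secondary C3 alcohol should again stay untouched. This fallback makes no new compound.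

**Further compounds**

F1 | step 8 | (3E,7R)-2-ethoxy-3-(hydroxymethyl)-4,8,8-trimethyldeca-1,3,9-trien-7-ol | C=C(OCC)/C(CO)=C(/CC[C@@H](O)C(C)(C)C=C)C
F2 | step 8 | (3E,7R)-7-hydroxy-3-(hydroxymethyl)-4,8,8-trimethyldeca-3,9-dien-2-one | CC(=O)/C(CO)=C(/CC[C@@H](O)C(C)(C)C=C)C
F3 | step 8 | (4R,7E)-4-hydroxy-8-(hydroxymethyl)-3,3,7-trimethyl-9-oxodec-7-enal | CC(=O)/C(CO)=C(/CC[C@@H](O)C(C)(C)CC=O)C
F4 | step 8 | (3R)-3-hydroxy-6-(1-hydroxy-3-oxobutan-2-yl)-2,2,6-trimethylcyclohexane-1-carbaldehyde (ring centres as in 14, side-chain centre not fixed) | CC(=O)C(CO)[C@]1(C)CC[C@@H](O)C(C)(C)[C@H]1C=O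
F5 | step 8 | 4,6-dihydroxy-1-(hydroxymethyl)-5,5,8a-trimethyloctahydronaphthalen-2(1H)-one (4a, 6 and 8a as in 14) | O=C1CC(O)[C@@H]2C(C)(C)[C@H](O)CC[C@@]2(C)C1CO
F6 | step 3 | (R)-7,7-dimethylnon-8-en-2-yne-1,6-diol | OCC#CCC[C@@H](O)C(C)(C)C=C
F0 | step 11 | none | none
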